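**Retrosynthetic overview**
1. Target 18 ⇐ triol 17 (selective 2,15-diacetylation) ⇐ 3-oxo ester 13 (C2–O by enolate hydroxylation, C3–OH by equatorial hydride delivery, ester reduced in the same flask).
2. Ring B, closed last: C9–C10 bond by catalytic asymmetric proton-initiated cation–olefin cyclization of the monocyclic β,γ-enone 12 (sets C5, C9, C10; ends as the 7-ene).
3. Ring A: one-carbon ring enlargement of the cyclopentenyl carbinol 11 by 1,2-shift of the ring alkenyl carbon C5 from C3 to C4 (semipinacol type), which creates the C4 gem-dimethyl carbon and the C3 carbonyl.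
4. 11 ⇐ enone 9 + isopropenyl Grignard; 9 ⇐ 2-bromo-3-methylcyclopentenone + diene 6 (hydroboration, B-alkyl Suzuki); 6 ⇐ methyl crotonate + butenyl Grignard (asymmetric conjugate addition sets C13), then methacrolein cross-metathesis and methylenation.
5. Ring order: purchased five-membered ring → ring A by enlargement (step 6) → ring B by cyclization (step 7).

Assumption: 2-bromo-3-methylcyclopent-2-en-1-one and the two Grignard solutions are bought as such, and in the two catalyst-controlled steps (1 and 7) the ligand or catalyst antipode is the one that gives the configuration drawn. Labdane numbering is used for ring and side-chain positions.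

**Step 1**
Reactants: 1 methyl (2E)-but-2-enoate; 2 but-3-en-1-ylmagnesium bromide
Product: 3 methyl (3S)-3-methylhept-6-enoate
Conditions: CuI (2 mol %), enantiopure Tol-BINAP (3 mol %), t-BuOMe, −40 °C; then 1 M HCl
Reagents that add atoms: none
Why: Copper-catalysed asymmetric conjugate addition of a primary alkyl Grignard reagent to a crotonate (known reaction class); the chiral copper–bisphosphine complex delivers the butenyl group to the Re face of C3 and so sets the (S) centre that becomes C13.

**Step 2**
Reactants: 3 methyl (3S)-3-methylhept-6-enoate; 4 2-methylprop-2-enal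
Product: 5 methyl (3S,6E)-3,7-dimethyl-8-oxooct-6-enoate
Conditions: second-generation Hoveyda–Grubbs catalyst RuCl2(H2IMes)(=CH-C6H4-2-OiPr) (5 mol %), 4 (4 equiv), CH2Cl2, 40 °C
Reagents that add atoms: none
Why: Olefin cross-metathesis of a terminal alkene with methacrolein, which is E-selective because the conjugated trisubstituted enal is the thermodynamic product and does not re-enter metathesis; ethene is lost.

**Step 3**
Reactants: 5 methyl (3S,6E)-3,7-dimethyl-8-oxooct-6-enoate
Product: 6 methyl (3S,6E)-3,7-dimethylnona-6,8-dienoate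
Conditions: Ph3PCH3Br, NaN(SiMe3)2, THF, 0 °C; then 5, −78 → 0 °C
Reagents that add atoms: methyltriphenylphosphonium bromide (as its ylide), C[P+](c1ccccc1)(c1ccccc1)c1ccccc1.[Br-]
Why: Wittig methylenation; the non-stabilised ylide reacts with the aldehyde far faster than with the methyl ester and leaves the E alkene untouched.

**Step 4**
Reactants: 6 methyl (3S,6E)-3,7-dimethylnona-6,8-dienoate; 7 2-bromo-3-methylcyclopent-2-en-1-one
Product: 9 methyl (3S,6E)-3,7-dimethyl-9-(2-methyl-5-oxocyclopent-1-en-1-yl)non-6-enoate, via B-alkyl-9-BBN adduct 8 (not isolated)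
Conditions: 9-BBN-H (1.1 equiv), THF, 0 → 23 °C; then 7, PdCl2(dppf) (5 mol %), AsPh3 (10 mol %), Cs2CO3, DMF/H2O, 23 °C
Reagents that add atoms: none
Why: 9-BBN hydroborates only the terminal vinyl group of the 2-substituted 1,3-diene (boron on the end carbon, future C6), and B-alkyl Suzuki–Miyaura coupling with the α-bromo enone (known for 2-halocycloalkenones) forms the C5–C6 bond without touching the ester.

**Step 5**
Reactants: 9 methyl (3S,6E)-3,7-dimethyl-9-(2-methyl-5-oxocyclopent-1-en-1-yl)non-6-enoate; 10 prop-1-en-2-ylmagnesium bromide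
Product: 11 methyl (3S,6E)-9-[5-hydroxy-2-methyl-5-(prop-1-en-2-yl)cyclopent-1-en-1-yl]-3,7-dimethylnon-6-enoate (both carbinol epimers)
Conditions: 10 (1.3 equiv), LaCl3·2LiCl (0.3 equiv), THF, −78 → −40 °C; then H2O (pH 7 buffer)
Reagents that add atoms: none
Why: Grignard 1,2-addition to the enone carbonyl (lanthanum chloride activation suppresses enolisation; the ketone reacts far faster than the ester at −78 °C); the new carbinol centre forms as both epimers, which does not matter because it becomes the C3 carbonyl in step 6.

**Step 6**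
Reactants: 11 methyl (3S,6E)-9-[5-hydroxy-2-methyl-5-(prop-1-en-2-yl)cyclopent-1-en-1-yl]-3,7-dimethylnon-6-enoate
Product: 12 methyl (3S,6E)-3,7-dimethyl-9-(2,6,6-trimethyl-5-oxocyclohex-1-en-1-yl)non-6-enoate
Conditions: cobalt salen complex N,N′-bis(3,5-di-tert-butylsalicylidene)-1,2-cyclohexanediaminocobalt, C36H52CoN2O2 (5 mol %), 1-fluoro-2,4,6-trimethylpyridinium triflate (1.2 equiv), PhSiH3 (1.2 equiv), acetone, 0 °C
Reagents that add atoms: none
Why: Proposed new method: a cobalt hydride (from the salen cobalt fluoride and PhSiH3) transfers a hydrogen atom selectively to the 1,1-disubstituted isopropenyl alkene (tri- and tetrasubstituted alkenes react far more slowly), the tertiary C4 radical (or the cation after oxidation by the catalyst) is attacked by the neighbouring ring alkenyl carbon C5 in a 3-exo closure, and the cyclopropylcarbinyl species opens at the C3–C5 bond to the oxygen-stabilised C3 radical/cation, which is oxidised and deprotonated to the ketone, so that C5 has shifted from C3 to C4 and the five-membered ring has become ring A with its gem-dimethyl carbon next to the C3 carbonyl without acid that would ionise the bis-allylic alcohol; the closest known reaction is the cobalt-catalysed hydrogen-atom-transfer radical–polar crossover semipinacol rearrangement of tertiary allylic alcohols, not shown for an unstrained cyclopentenyl carbinol with alkenyl shift beside two other alkenes.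

**Step 7**
Reactants: 12 methyl (3S,6E)-3,7-dimethyl-9-(2,6,6-trimethyl-5-oxocyclohex-1-en-1-yl)non-6-enoate
Product: 13 methyl (5S,9R,10S,13S)-3-oxolabd-7-en-15-oate
Conditions: chiral imidodiphosphorimidate acid HN[P(=NSO2CF3)(O2C20H10Ar2)]2 (Ar = 3,5-(CF3)2C6H3; 5 mol %), (CF3)3COH/CH2Cl2 (1:4), −40 °C
Reagents that add atoms: none
Why: Proposed new method: the confined chiral Brønsted acid protonates one diastereotopic face of the tetrasubstituted ring alkene at C5, the tertiary C10 cation is captured inside the chiral pocket by the (E)-trisubstituted side-chain alkene through a chair-like transition state (H-5 and the C10 methyl trans-diaxial, C9 side chain equatorial, hence 5S,9R,10S), and the C8 cation loses H-7 to the catalyst anion to give the 7-ene and regenerate the acid, while the C3 carbonyl blocks the usual C4-to-C5 methyl shift; the closest known reactions are the confined-acid and Lewis-acid-assisted-Brønsted-acid catalysed enantioselective proton-initiated polyene cyclizations of acyclic terminal alkenes and the achiral superacid cyclizations of β-monocyclic terpenoids to drimanes.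

**Step 8**
Reactants: 13 methyl (5S,9R,10S,13S)-3-oxolabd-7-en-15-oate
Product: 15 methyl (2S,5S,9R,10S,13S)-2-hydroxy-3-oxolabd-7-en-15-oate, via potassium enolate 14 (not isolated)
Conditions: KN(SiMe3)2 (1.1 equiv), THF, −78 °C; then 3-phenyl-2-(phenylsulfonyl)oxaziridine; then AcOH
Reagents that add atoms: 3-phenyl-2-(phenylsulfonyl)oxaziridine, O=S(=O)(c1ccccc1)N1OC1c1ccccc1
Why: Enolate hydroxylation with a Davis oxaziridine; the ketone can enolise only towards C2 (C4 is quaternary) and is deprotonated in preference to the less acidic ester, and the oxidant approaches C2 from the face opposite the axial C10 and C4 methyl groups, giving the equatorial (2S) alcohol.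

**Step 9**
Reactants: 15 methyl (2S,5S,9R,10S,13S)-2-hydroxy-3-oxolabd-7-en-15-oate
Product: 17 (2S,3R,5S,9R,10S,13S)-labd-7-ene-2,3,15-triol, via dihydroxy ester 16 (not isolated)
Conditions: LiBH(s-Bu)3 (2.5 equiv), THF, −78 °C; then LiAlH4 (2 equiv), −78 → 0 °C; Fieser work-up
Reagents that add atoms: none
Why: Bulky trialkylborohydride reduction (equatorial hydride delivery to a 4,4-dimethyl-3-oxo ring A gives the axial alcohol, here cis to the C2 hydroxyl, 3R), followed in the same flask by LiAlH4 reduction of the methyl ester to the primary alcohol.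

**Step 10**
Reactants: 17 (2S,3R,5S,9R,10S,13S)-labd-7-ene-2,3,15-triol
Product: 18 (2S,3R,5S,9R,10S,13S)-3-hydroxylabd-7-ene-2,15-diyl diacetate
Conditions: Ac2O (2.2 equiv), pyridine, CH2Cl2, 0 °C
Reagents that add atoms: acetic anhydride, CC(=O)OC(C)=O
Why: Selective acetylation; the primary C15 hydroxyl and the equatorial C2 hydroxyl are acylated, whereas the axial C3 hydroxyl next to the gem-dimethyl carbon is too hindered to react under these conditions.

**Compound list**
1 | methyl (2E)-but-2-enoate | C/C=C/C(=O)OC | starting material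
2 | but-3-en-1-ylmagnesium bromide | C=CCC[Mg]Br | starting material
3 | methyl (3S)-3-methylhept-6-enoate | COC(=O)C[C@@H](C)CCC=C | intermediate
4 | 2-methylprop-2-enal | CC(=C)C=O | starting material
5 | methyl (3S,6E)-3,7-dimethyl-8-oxooct-6-enoate | COC(=O)C[C@@H](C)CC/C=C(\C)C=O | intermediate
6 | methyl (3S,6E)-3,7-dimethylnona-6,8-dienoate | COC(=O)C[C@@H](C)CC/C=C(\C)C=C | intermediate
7 | 2-bromo-3-methylcyclopent-2-en-1-one | CC1=C(Br)C(=O)CC1 | starting material
8 | methyl (3S,6E)-9-(9-borabicyclo[3.3.1]nonan-9-yl)-3,7-dimethylnon-6-enoate | COC(=O)C[C@@H](C)CC/C=C(\C)CCB1C2CCCC1CCC2 | intermediate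
9 | methyl (3S,6E)-3,7-dimethyl-9-(2-methyl-5-oxocyclopent-1-en-1-yl)non-6-enoate | COC(=O)C[C@@H](C)CC/C=C(\C)CCC1=C(C)CCC1=O | intermediate
10 | prop-1-en-2-ylmagnesium bromide | CC(=C)[Mg]Br | starting material
11 | methyl (3S,6E)-9-[5-hydroxy-2-methyl-5-(prop-1-en-2-yl)cyclopent-1-en-1-yl]-3,7-dimethylnon-6-enoate (both carbinol epimers) | COC(=O)C[C@@H](C)CC/C=C(\C)CCC1=C(C)CCC1(O)C(C)=C | intermediate
12 | methyl (3S,6E)-3,7-dimethyl-9-(2,6,6-trimethyl-5-oxocyclohex-1-en-1-yl)non-6-enoate | COC(=O)C[C@@H](C)CC/C=C(\C)CCC1=C(C)CCC(=O)C1(C)C | intermediate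
13 | methyl (5S,9R,10S,13S)-3-oxolabd-7-en-15-oate | COC(=O)C[C@@H](C)CC[C@@H]1C(C)=CC[C@@H]2C(C)(C)C(=O)CC[C@@]12C | intermediate
14 | potassium (5S,9R,10S,13S)-15-methoxy-15-oxolabda-2,7-dien-3-olate | COC(=O)C[C@@H](C)CC[C@@H]1C(C)=CC[C@@H]2C(C)(C)C([O-])=CC[C@@]12C.[K+] | intermediate
15 | methyl (2S,5S,9R,10S,13S)-2-hydroxy-3-oxolabd-7-en-15-oate | COC(=O)C[C@@H](C)CC[C@@H]1C(C)=CC[C@@H]2C(C)(C)C(=O)[C@@H](O)C[C@@]12C | intermediate
16 | methyl (2S,3R,5S,9R,10S,13S)-2,3-dihydroxylabd-7-en-15-oate | COC(=O)C[C@@H](C)CC[C@@H]1C(C)=CC[C@@H]2C(C)(C)[C@@H](O)[C@@H](O)C[C@@]12C | intermediate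
17 | (2S,3R,5S,9R,10S,13S)-labd-7-ene-2,3,15-triol | OCC[C@@H](C)CC[C@@H]1C(C)=CC[C@@H]2C(C)(C)[C@@H](O)[C@@H](O)C[C@@]12C | intermediate
18 | (2S,3R,5S,9R,10S,13S)-3-hydroxylabd-7-ene-2,15-diyl diacetate | CC(=O)OCC[C@@H](C)CC[C@@H]1C(C)=CC[C@@H]2C(C)(C)[C@@H](O)[C@@H](OC(C)=O)C[C@@]12C | target

**Step count**
Total: 10 steps. Longest linear sequence: 10 steps (steps 1–10; 4, 7 and 10 are purchased and enter directly).

**Steps most likely to fail**

Step 6 (new ring enlargement). Risks are hydrogen-atom transfer to the side-chain alkene, epoxide formation in place of the shift, and loss of the bis-allylic hydroxyl. The fallback is the known selenium-mediated ring enlargement; it sets out from 9 and returns at 12. Enone 9 is treated at −78 °C in THF with 2-lithio-2-(methylselanyl)propane (from 2,2-bis(methylselanyl)propane and n-BuLi), which adds 1,2 to the carbonyl and gives the β-hydroxy selenide methyl (3S,6E)-9-{5-hydroxy-2-methyl-5-[2-(methylselanyl)propan-2-yl]cyclopent-1-en-1-yl}-3,7-dimethylnon-6-enoate F1. AgBF4 on basic Al2O3 in CH2Cl2 then removes methaneselenolate from the tertiary carbon while the ring alkenyl carbon migrates, giving 12; the alumina takes up the acid that would otherwise start ring B closure.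

Step 7 (new asymmetric bicyclization). Risks are low facial selectivity, catalyst binding by the ketone and ester, and 8(17)- or 8-ene isomers from the final proton loss. The fallback uses known chemistry with an auxiliary stereocentre; it sets out from 12 and returns at 13. Corey–Bakshi–Shibata reduction of 12 ((S)-Me-CBS oxazaborolidine, catecholborane, toluene, −78 °C; the quaternary C4 side is the large group) gives the alcohol methyl (3S,6E)-9-[(5R)-5-hydroxy-2,6,6-trimethylcyclohex-1-en-1-yl]-3,7-dimethylnon-6-enoate F2. Superacid cyclization (FSO3H, 2-nitropropane, −78 °C), the established way to close drimane and labdane B rings from β-monocyclic precursors, gives trans-fused bicyclic alcohols. Of these, methyl (3R,5S,9R,10S,13S)-3-hydroxylabd-7-en-15-oate F3 (oxygen equatorial) has the required core. The product with the mirror-image core is a diastereomer of F3, so it is removed on silica whatever the facial ratio; if it dominates, the antipodal reduction catalyst is used instead. Dess–Martin periodinane oxidation of F3 gives 13.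

Step 9 (axial alcohol at C3). The risk is competing axial hydride attack, which gives the equatorial 3-epimer. The fallback replaces substrate approach control by catalyst control; it sets out from 15 and returns at 17. Transfer hydrogenation of 15 with RuCl(p-cymene)(TsDPEN) (antipode matched to the existing C2 centre) and HCO2H/Et3N, a method that reduces α-hydroxy ketones without touching alkenes or esters, gives the cis-diol ester 16, now isolated. LiAlH4 then reduces the ester to 17. No new compound arises.

**Further compounds**
F1 | step 6 | methyl (3S,6E)-9-{5-hydroxy-2-methyl-5-[2-(methylselanyl)propan-2-yl]cyclopent-1-en-1-yl}-3,7-dimethylnon-6-enoate | COC(=O)C[C@@H](C)CC/C=C(\C)CCC1=C(C)CCC1(O)C(C)(C)[Se]C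
F2 | step 7 | methyl (3S,6E)-9-[(5R)-5-hydroxy-2,6,6-trimethylcyclohex-1-en-1-yl]-3,7-dimethylnon-6-enoate | COC(=O)C[C@@H](C)CC/C=C(\C)CCC1=C(C)CC[C@@H](O)C1(C)C
F3 | step 7 | methyl (3R,5S,9R,10S,13S)-3-hydroxylabd-7-en-15-oate | COC(=O)C[C@@H](C)CC[C@@H]1C(C)=CC[C@@H]2C(C)(C)[C@H](O)CC[C@@]12C
F0 | step 9 | none | none
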